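In a one-step world, electrophile + nucleophile → target, one nucleophile pays for one electrophile, so Monday's run, charged with 84.0% of a nucleophile per electrophile, should reach that much target.

| setting | Monday's | Friday's | red | amber |
|---|---|---|---|---|
| electrophile | 0.050 M | 0.050 M | 0.050 M | 0.050 M |
| nucleophile | 0.042 M | 0.068 M | 0.0550 M | 0.110 M |
| remark | run made earlier | run made earlier |  |  |
| time |  |  | 8.0 h | 8.0 h |

- Monday's (time / h: electrophile / %, target / %): 0.333: 63.6, 36.6; 0.667: 58.7, 40.8; 1.50: 57.7, 41.7; 4.00: 57.3, 43.0
- Friday's (time / h: electrophile / %, target / %): 0.333: 43.8, 55.2; 0.667: 36.4, 63.8; 1.50: 32.8, 67.5; 4.00: 32.9, 67.0

(scatter of a reading: 0.3 percentage points)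

- the analysis behind the earlier runs scatters by 0.3 percentage points, standard deviation
- what may be going on: electrophile + nucleophile <-> acid set free + target; nucleophile + acid set free <-> protonated nucleophile; 2 nucleophile -> self-condensation product

But Monday's target stands at 43.0% after 4.00 h, less than that, and Friday's, with more nucleophile than electrophile, stands at 67.0%. From 1.50 h to 4.00 h, Monday's target moves by 1.3 percentage points and Friday's by 0.5 points, so both runs have nearly stopped with electrophile left.

The next step on the list points to a cost: nucleophile + acid set free → protonated nucleophile. Compare rates at one moment: each forward turn frees one acid, and if capture keeps pace, it uses nucleophile as fast as the forward step does. So two nucleophiles go per target, and as c(nucleophile) sinks, the forward rate sinks with it.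

The rule, for a flask with too little nucleophile to take up its electrophile at two for one, is the two-for-one share, c(nucleophile) charged over two times c(electrophile) charged, for red 55.0%. It gives 42.0% for Monday's run and 68.0% for Friday's, close to both readings.

- part of the electrophile that has reacted at the end, red
- part of the electrophile that has reacted at the end, amber
- what raising the concentration of nucleophile from its lowest to its highest value here does to the part of the electrophile that has reacted (changes below 5 percentage points count as none) (no change / it falls / it rises)

The time asked is longer than those stops, so I take 55.0% for red. Amber's share is 110%, so there electrophile is the limiting reagent, and I take 100%.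

The forecast agrees on red with 55%, stands below me on amber with 96%, says it rises, and rests on this: “each electrophile reacted costs two nucleophiles”.

The flasks give 55.1% for red and 99.3% for amber, so it rises, by 44 points.

    electrophile + nucleophile ⇌ acid set free + target (K = 1.50, k = 1.39 M⁻¹ min⁻¹)
    nucleophile + acid set free ⇌ protonated nucleophile, settled at all times (K = 47600 M⁻¹)
    2 nucleophile → self-condensation product (k = 0.00311 M⁻¹ min⁻¹)

Red ends beside its share of 55.0%, with free nucleophile at 1.2% of its charge. Take red again with electrophile raised to 0.085 M: its share is 32.4%. That flask gives 32.8% at 8.00 h, with free nucleophile at 0.78% of its charge and 67.2% of its electrophile left.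

The data are simulated from invented constants, and the scatter is random.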